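**Retrosynthetic overview**

1. Last events: hydrogenolysis of ten benzyl ethers, preceded by the C4–C5′ bond. The protected 2,3-cis-flavan-3-ol enters as its C4 cation (from a C4 ether) and the flavonol as its C5 zinc reagent (from a C5 bromide), so the link forms trans to O3 and only at C5.
2. Both pyran rings are cut across the same two bonds, O1–C8a and C2–C3. Each half therefore comes from a 3,4-bis(benzyloxy)phenyl C1 carbonyl unit (aldehyde or ester) and a C6–C2 haloarene.
3. Flavan ring (key step): the aldehyde C=O is annulated onto a ring A unit that carries C4–C3 as CH2–CH(Bpin)2 and bromine on C8a. A copper-catalysed syn addition makes C2–C3 with both stereocentres, palladium closes O1–C8a, and oxidation turns C3–B into C3–OH.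
4. Enabling feature: C3 of the flavan pyran ring is a carbinol carbon between C2 and the benzylic CH2 (C4), and C8a of ring A is ortho to C4a. C3 can thus be a doubly borylated nucleophile: one boron is spent on C2–C3, the other is the masked O3 and keeps O3 out of the ether closure. The C2 oxygen then sits in reach of C8a.
5. Ring order: flavan pyran ring (step 5), flavonol pyranone ring by Claisen condensation/SNAr (step 10), union (step 11). All benzene rings are bought.

Key step: step 5

Remark: 2-bromo-3,4-dihydroxybenzaldehyde and 5-bromo-3-fluorobenzene-1,2-diol are taken as catalogue compounds; the C4 configuration of 12 is drawn as the expected 3,4-trans isomer and is erased in step 11.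

**Route**

Step 1
Reactants: 1 2-bromo-3,4-dihydroxybenzaldehyde
Product: 2 3,4-bis(benzyloxy)-2-bromobenzaldehyde
Conditions: BnBr, K2CO3, DMF, 50 °C
Reagents that add atoms: benzyl bromide, BrCc1ccccc1
Why: Williamson ether synthesis alkylates both phenoxides, while the aldehyde and the aryl bromide are inert to K2CO3.

Step 2
Reactants: 2 3,4-bis(benzyloxy)-2-bromobenzaldehyde
Product: 3 [3,4-bis(benzyloxy)-2-bromophenyl]methanol
Conditions: NaBH4, THF/MeOH, 0 °C
Reagents that add atoms: none
Why: Hydride reduction of the aldehyde with NaBH4 is chemoselective and leaves the aryl bromide and the benzyl ethers untouched.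

Step 3
Reactants: 3 [3,4-bis(benzyloxy)-2-bromophenyl]methanol
Product: 4 1,2-bis(benzyloxy)-3-bromo-4-(bromomethyl)benzene
Conditions: PBr3, CH2Cl2, 0 °C
Reagents that add atoms: phosphorus tribromide, BrP(Br)Br
Why: Bromination of the electron-rich benzylic alcohol through its phosphite ester (SN2) should be fast at 0 °C, and the bromide is used without storage.

Step 4
Reactants: 4 1,2-bis(benzyloxy)-3-bromo-4-(bromomethyl)benzene; 5 bis(4,4,5,5-tetramethyl-1,3,2-dioxaborolan-2-yl)methane
Product: 6 2,2′-{2-[3,4-bis(benzyloxy)-2-bromophenyl]ethane-1,1-diyl}bis(4,4,5,5-tetramethyl-1,3,2-dioxaborolane)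
Conditions: lithium 2,2,6,6-tetramethylpiperidide, THF, 0 °C; then 4, 0 °C to rt
Reagents that add atoms: none
Why: Deprotonated 5 is a soft, boron-stabilised carbanion that alkylates the benzylic bromide by SN2 without touching the aryl bromide (deprotonative alkylation of a geminal diboronate).

Step 5
Reactants: 6 the geminal diboronate from step 4; 7 3,4-bis(benzyloxy)benzaldehyde
Product: 10 (2R,3R)-7,8-bis(benzyloxy)-2-[3,4-bis(benzyloxy)phenyl]-3,4-dihydro-2H-chromen-3-ol, via syn-hydroxyboronate 8 (not isolated), via 3-borylchromane 9 (not isolated)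
Conditions: Cu(NCMe)4PF6 (10 mol %), BINOL-derived monodentate phosphoramidite (the enantiomer that gives the (1S,2R) adduct), lithium tert-pentoxide (1.5 equiv), THF, 22 °C; then Pd(OAc)2 (5 mol %), 2-(di-tert-butylphosphino)-1,1′-binaphthyl, toluene, 50 °C; then 30% H2O2, pH 7 phosphate buffer, 0 °C to rt
Reagents that add atoms: hydrogen peroxide, OO
Why: Lithium tert-pentoxide turns 6 into an α-boryl alkylcopper that adds to aldehyde 7 on the chiral phosphoramidite–copper complex through a closed transition state, forming C2–C3 and the syn (1S,2R) alkoxide 8; zerovalent palladium then inserts into the C8a–Br bond, the C2 alkoxide binds to palladium and C–O reductive elimination forms O1–C8a (9), after which H2O2 converts C3–B into C3–OH with retention. The closest known reaction types are the copper-catalysed enantio- and syn-selective 1,2-addition of 1,1-diborylalkanes to aryl aldehydes and the palladium-catalysed intramolecular etherification of bromoaryl alcohols to chromans (Buchwald–Hartwig-type C–O coupling), here telescoped into a formal [4+2] annulation of the aldehyde C=O. The pyran ring closes in a formally 6-exo sense (O1 onto C8a through a seven-membered palladacycle), and the competing five-membered closure through the C3 oxygen cannot occur because C3 still carries boron at that point. C2 and C3 are both set in the copper stage (absolute sense by the ligand enantiomer, syn relationship by the transition state) and are not touched afterwards, since the etherification breaks no bond at C2 and the oxidation retains C3. The step needs palladium to choose the aryl bromide over the secondary alkyl boronate and needs the β-boryl alkoxide to survive without boron–oxygen elimination; the low temperature, the use of 6 as the limiting component and the slow transmetalation of a secondary alkyl–Bpin should secure this.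

Step 6
Reactants: 10 the flavan-3-ol from step 5
Product: 11 (2R,3R)-3,7,8-tris(benzyloxy)-2-[3,4-bis(benzyloxy)phenyl]-3,4-dihydro-2H-chromene
Conditions: NaH, BnBr, Bu4NI (cat.), DMF, 0 °C to rt
Reagents that add atoms: benzyl bromide, BrCc1ccccc1
Why: Williamson etherification of the secondary alkoxide protects O3, so that the later cation chemistry at C4 has no free neighbouring hydroxyl; no stereocentre is touched.

Step 7
Reactants: 11 the penta-O-benzyl flavan from step 6
Product: 12 (2R,3R,4S)-3,7,8-tris(benzyloxy)-2-[3,4-bis(benzyloxy)phenyl]-4-(2-ethoxyethoxy)-3,4-dihydro-2H-chromene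
Conditions: DDQ, 2-ethoxyethanol, CH2Cl2, rt
Reagents that add atoms: 2-ethoxyethanol, CCOCCO
Why: DDQ abstracts hydride from C4, which is activated by O7 (para through ring A) and by O1 and whose C–H bond is aligned with the ring A π system, and the cation is trapped by the alcohol trans to the C3 substituent (oxidative benzylic etherification known for benzylated flavan-3-ols).

Step 8
Reactants: 13 5-bromo-3-fluorobenzene-1,2-diol
Product: 14 1,2-bis(benzyloxy)-5-bromo-3-fluorobenzene
Conditions: BnBr, K2CO3, DMF, 50 °C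
Reagents that add atoms: benzyl bromide, BrCc1ccccc1
Why: Williamson ether synthesis on both phenoxides; the aryl halides are inert under these conditions.

Step 9
Reactants: 14 1,2-bis(benzyloxy)-5-bromo-3-fluorobenzene; 15 2-(benzyloxy)-N-methoxy-N-methylacetamide
Product: 16 2-(benzyloxy)-1-[3,4-bis(benzyloxy)-6-bromo-2-fluorophenyl]ethan-1-one
Conditions: LiN(iPr)2 (commercial solution), THF, −78 °C; then 15, −78 to −20 °C; aq NH4Cl
Reagents that add atoms: none
Why: Directed ortho-lithiation removes the ring proton flanked by fluorine and bromine (the most acidic one) at −78 °C, where the aryllithium should not lose lithium halide, and the amide acylates it without over-addition (Weinreb ketone synthesis).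

Step 10
Reactants: 16 the fluoro ketone from step 9; 17 methyl 3,4-bis(benzyloxy)benzoate
Product: 19 3,7,8-tris(benzyloxy)-2-[3,4-bis(benzyloxy)phenyl]-5-bromo-4H-chromen-4-one, via 1,3-diketone 18 (not isolated)
Conditions: LiN(SiMe3)2 (2.5 equiv), THF, −78 °C to rt; then DMF, 60 °C
Reagents that add atoms: none
Why: Crossed Claisen condensation of the enolate of 16 with the non-enolisable ester gives the diketone enolate, whose oxygen displaces the fluoride ortho to the aryl ketone by intramolecular SNAr (6-exo) to close the pyranone; the aryl fluoride should react far faster than the aryl bromide.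

Step 11
Reactants: 12 the C4 ether from step 7; 19 the 5-bromoflavonol ether from step 10
Product: 21 3,7,8-tris(benzyloxy)-2-[3,4-bis(benzyloxy)phenyl]-5-{(2R,3R,4S)-3,7,8-tris(benzyloxy)-2-[3,4-bis(benzyloxy)phenyl]-3,4-dihydro-2H-chromen-4-yl}-4H-chromen-4-one, via arylzinc bromide 20 (not isolated)
Conditions: 19, Zn dust, CoBr2 (10 mol %), allyl chloride (cat.), MeCN, rt; then 12, BF3·OEt2, CH2Cl2, −40 to 0 °C
Reagents that add atoms: none
Why: Proposed new method: BF3·OEt2 should ionise the C4 ether of 12 to the flavan-4-yl cation (stabilised by O7 through ring A and by O1), which arylzinc bromide 20 should capture at its zinc-bearing carbon from the face opposite the C3 benzyloxy group (also the face remote from the C2 aryl group), giving the 3,4-trans (4S) product joined through C5 of the flavonol because the nucleophilic site is fixed by the former C–Br bond; the closest known reaction types are the Lewis-acid-mediated, 3,4-trans-selective C4 arylation of 4-alkoxyflavan-3-ols by electron-rich arenes (Friedel–Crafts type) and the uncatalysed coupling of arylzinc reagents with oxocarbenium ions from glycosyl halides, and the zinc reagent is made by cobalt-catalysed zinc insertion, which tolerates the chromone carbonyl.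

Step 12
Reactants: 21 the deca-O-benzyl biflavonoid from step 11
Product: 22 5-[(2R,3R,4S)-2-(3,4-dihydroxyphenyl)-3,7,8-trihydroxy-3,4-dihydro-2H-chromen-4-yl]-2-(3,4-dihydroxyphenyl)-3,7,8-trihydroxy-4H-chromen-4-one
Conditions: H2 (1 atm), Pd(OH)2/C, THF/MeOH, rt, under argon on work-up
Reagents that add atoms: none
Why: Hydrogenolysis should cleave all ten benzyl ethers while the chromone double bond, the C2–O1 benzylic ether and the C4–aryl bonds stay intact, and no stereocentre is touched.

**Compound list**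

1 | 2-bromo-3,4-dihydroxybenzaldehyde | O=Cc1ccc(O)c(O)c1Br | starting material
2 | 3,4-bis(benzyloxy)-2-bromobenzaldehyde | O=Cc1ccc(OCc2ccccc2)c(OCc2ccccc2)c1Br | intermediate
3 | [3,4-bis(benzyloxy)-2-bromophenyl]methanol | OCc1ccc(OCc2ccccc2)c(OCc2ccccc2)c1Br | intermediate
4 | 1,2-bis(benzyloxy)-3-bromo-4-(bromomethyl)benzene | BrCc1ccc(OCc2ccccc2)c(OCc2ccccc2)c1Br | intermediate
5 | bis(4,4,5,5-tetramethyl-1,3,2-dioxaborolan-2-yl)methane | CC1(C)OB(CB2OC(C)(C)C(C)(C)O2)OC1(C)C | starting material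
6 | 2,2′-{2-[3,4-bis(benzyloxy)-2-bromophenyl]ethane-1,1-diyl}bis(4,4,5,5-tetramethyl-1,3,2-dioxaborolane) | CC1(C)OB(OC1(C)C)C(Cc1ccc(OCc2ccccc2)c(OCc2ccccc2)c1Br)B1OC(C)(C)C(C)(C)O1 | intermediate
7 | 3,4-bis(benzyloxy)benzaldehyde | O=Cc1ccc(OCc2ccccc2)c(OCc2ccccc2)c1 | starting material
8 | (1S,2R)-1-[3,4-bis(benzyloxy)phenyl]-3-[3,4-bis(benzyloxy)-2-bromophenyl]-2-(4,4,5,5-tetramethyl-1,3,2-dioxaborolan-2-yl)propan-1-ol (syn-hydroxyboronate) | O[C@H](c1ccc(OCc2ccccc2)c(OCc2ccccc2)c1)[C@@H](Cc1ccc(OCc2ccccc2)c(OCc2ccccc2)c1Br)B1OC(C)(C)C(C)(C)O1 | intermediate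
9 | (2S,3R)-7,8-bis(benzyloxy)-2-[3,4-bis(benzyloxy)phenyl]-3-(4,4,5,5-tetramethyl-1,3,2-dioxaborolan-2-yl)-3,4-dihydro-2H-chromene | C1c2ccc(OCc3ccccc3)c(OCc3ccccc3)c2O[C@H](c2ccc(OCc3ccccc3)c(OCc3ccccc3)c2)[C@@H]1B1OC(C)(C)C(C)(C)O1 | intermediate
10 | (2R,3R)-7,8-bis(benzyloxy)-2-[3,4-bis(benzyloxy)phenyl]-3,4-dihydro-2H-chromen-3-ol | C1c2ccc(OCc3ccccc3)c(OCc3ccccc3)c2O[C@H](c2ccc(OCc3ccccc3)c(OCc3ccccc3)c2)[C@@H]1O | intermediate
11 | (2R,3R)-3,7,8-tris(benzyloxy)-2-[3,4-bis(benzyloxy)phenyl]-3,4-dihydro-2H-chromene | C1c2ccc(OCc3ccccc3)c(OCc3ccccc3)c2O[C@H](c2ccc(OCc3ccccc3)c(OCc3ccccc3)c2)[C@@H]1OCc1ccccc1 | intermediate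
12 | (2R,3R,4S)-3,7,8-tris(benzyloxy)-2-[3,4-bis(benzyloxy)phenyl]-4-(2-ethoxyethoxy)-3,4-dihydro-2H-chromene | CCOCCO[C@H]1c2ccc(OCc3ccccc3)c(OCc3ccccc3)c2O[C@H](c2ccc(OCc3ccccc3)c(OCc3ccccc3)c2)[C@@H]1OCc1ccccc1 | intermediate
13 | 5-bromo-3-fluorobenzene-1,2-diol | Oc1cc(Br)cc(F)c1O | starting material
14 | 1,2-bis(benzyloxy)-5-bromo-3-fluorobenzene | Fc1cc(Br)cc(OCc2ccccc2)c1OCc1ccccc1 | intermediate
15 | 2-(benzyloxy)-N-methoxy-N-methylacetamide | CON(C)C(=O)COCc1ccccc1 | starting material
16 | 2-(benzyloxy)-1-[3,4-bis(benzyloxy)-6-bromo-2-fluorophenyl]ethan-1-one | O=C(COCc1ccccc1)c1c(F)c(OCc2ccccc2)c(OCc2ccccc2)cc1Br | intermediate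
17 | methyl 3,4-bis(benzyloxy)benzoate | COC(=O)c1ccc(OCc2ccccc2)c(OCc2ccccc2)c1 | starting material
18 | 2-(benzyloxy)-1-[3,4-bis(benzyloxy)-6-bromo-2-fluorophenyl]-3-[3,4-bis(benzyloxy)phenyl]propane-1,3-dione | O=C(c1ccc(OCc2ccccc2)c(OCc2ccccc2)c1)C(OCc1ccccc1)C(=O)c1c(F)c(OCc2ccccc2)c(OCc2ccccc2)cc1Br | intermediate
19 | 3,7,8-tris(benzyloxy)-2-[3,4-bis(benzyloxy)phenyl]-5-bromo-4H-chromen-4-one | O=c1c(OCc2ccccc2)c(-c2ccc(OCc3ccccc3)c(OCc3ccccc3)c2)oc2c(OCc3ccccc3)c(OCc3ccccc3)cc(Br)c12 | intermediate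
20 | bromo{3,7,8-tris(benzyloxy)-2-[3,4-bis(benzyloxy)phenyl]-4-oxo-4H-chromen-5-yl}zinc | O=c1c(OCc2ccccc2)c(-c2ccc(OCc3ccccc3)c(OCc3ccccc3)c2)oc2c(OCc3ccccc3)c(OCc3ccccc3)cc([Zn]Br)c12 | intermediate
21 | 3,7,8-tris(benzyloxy)-2-[3,4-bis(benzyloxy)phenyl]-5-{(2R,3R,4S)-3,7,8-tris(benzyloxy)-2-[3,4-bis(benzyloxy)phenyl]-3,4-dihydro-2H-chromen-4-yl}-4H-chromen-4-one | O=c1c(OCc2ccccc2)c(-c2ccc(OCc3ccccc3)c(OCc3ccccc3)c2)oc2c(OCc3ccccc3)c(OCc3ccccc3)cc([C@H]3c4ccc(OCc5ccccc5)c(OCc5ccccc5)c4O[C@H](c4ccc(OCc5ccccc5)c(OCc5ccccc5)c4)[C@@H]3OCc3ccccc3)c12 | intermediate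
22 | 5-[(2R,3R,4S)-2-(3,4-dihydroxyphenyl)-3,7,8-trihydroxy-3,4-dihydro-2H-chromen-4-yl]-2-(3,4-dihydroxyphenyl)-3,7,8-trihydroxy-4H-chromen-4-one | O=c1c(O)c(-c2ccc(O)c(O)c2)oc2c(O)c(O)cc([C@H]3c4ccc(O)c(O)c4O[C@H](c4ccc(O)c(O)c4)[C@@H]3O)c12 | target

**Count and risks**

Total step count: 12. Longest linear sequence: 9 steps (steps 1 to 7, then 11 and 12).

Steps most likely to fail:

Step 11 (Proposed new method). The arylzinc reagent, weakened by chelation to the chromone carbonyl, may capture the cation too slowly, so that the cation loses the C3 proton to the enol ether or the zinc reagent is protonated. Fallback, from 12 and 19, returning at 21: 12 is treated with dry HCl in CH2Cl2/dioxane at −30 °C to give (2R,3S,4S)-3,7,8-tris(benzyloxy)-2-[3,4-bis(benzyloxy)phenyl]-4-chloro-3,4-dihydro-2H-chromene F1 (C4 configuration immaterial). F1 is joined to aryl bromide 19 by nickel-catalysed reductive cross-electrophile coupling (NiBr2·dme, 4,4′-di-tert-butyl-2,2′-bipyridine, Zn dust, NaI (cat.), DMA, rt), a known coupling of benzylic chlorides with aryl bromides. The C4 radical should be captured by the aryl–nickel species trans to the C3 benzyloxy group, giving 21.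

Step 5. The β-boryl alkoxide may lose boron by boron–oxygen elimination during the warm palladium stage, giving a 1,3-diarylpropene; the copper and phosphoramidite residues may also slow the palladium catalyst. Fallback, from 8, returning at 11 (boron is removed before the ether closure and O3 is blocked so that only O1 can close). The copper stage is run alone and 8 is isolated. TBSOTf/2,6-lutidine gives the O-silyl ether (1S,2R)-1-[3,4-bis(benzyloxy)phenyl]-3-[3,4-bis(benzyloxy)-2-bromophenyl]-1-[(tert-butyldimethylsilyl)oxy]-2-(4,4,5,5-tetramethyl-1,3,2-dioxaborolan-2-yl)propane F2. H2O2/pH 7 buffer gives (1R,2R)-1-[3,4-bis(benzyloxy)phenyl]-3-[3,4-bis(benzyloxy)-2-bromophenyl]-1-[(tert-butyldimethylsilyl)oxy]propan-2-ol F3. BnBr/Ag2O gives (1R,2R)-2-(benzyloxy)-1-[3,4-bis(benzyloxy)phenyl]-3-[3,4-bis(benzyloxy)-2-bromophenyl]-1-[(tert-butyldimethylsilyl)oxy]propane F4. Bu4NF gives (1R,2R)-2-(benzyloxy)-1-[3,4-bis(benzyloxy)phenyl]-3-[3,4-bis(benzyloxy)-2-bromophenyl]propan-1-ol F5. F5 is cyclised by the known palladium-catalysed intramolecular etherification (Pd(OAc)2, 2-(di-tert-butylphosphino)-1,1′-binaphthyl, Cs2CO3, toluene, 65 °C) to 11.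

Step 7. Hydride abstraction may occur at C2 instead of C4, because C2–H is benzylic, α to O1 and activated through the 2-aryl ring; the oxidation may also be sluggish because ring A has no C5 oxygen. Fallback, from 11, returning at 21: benzylic acetoxylation with Pb(OAc)4 in benzene (a ligand-transfer oxidation known for flavan ethers, in place of hydride abstraction by a quinone) gives (2R,3S,4S)-3,7,8-tris(benzyloxy)-2-[3,4-bis(benzyloxy)phenyl]-3,4-dihydro-2H-chromen-4-yl acetate F6. F6 takes the place of 12 in step 11 and is ionised by BF3·OEt2 in the same way, giving 21.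

**Further compounds**

F1 | step 11 | (2R,3S,4S)-3,7,8-tris(benzyloxy)-2-[3,4-bis(benzyloxy)phenyl]-4-chloro-3,4-dihydro-2H-chromene | Cl[C@H]1c2ccc(OCc3ccccc3)c(OCc3ccccc3)c2O[C@H](c2ccc(OCc3ccccc3)c(OCc3ccccc3)c2)[C@@H]1OCc1ccccc1
F2 | step 5 | (1S,2R)-1-[3,4-bis(benzyloxy)phenyl]-3-[3,4-bis(benzyloxy)-2-bromophenyl]-1-[(tert-butyldimethylsilyl)oxy]-2-(4,4,5,5-tetramethyl-1,3,2-dioxaborolan-2-yl)propane | CC(C)(C)[Si](C)(C)O[C@H](c1ccc(OCc2ccccc2)c(OCc2ccccc2)c1)[C@@H](Cc1ccc(OCc2ccccc2)c(OCc2ccccc2)c1Br)B1OC(C)(C)C(C)(C)O1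
F3 | step 5 | (1R,2R)-1-[3,4-bis(benzyloxy)phenyl]-3-[3,4-bis(benzyloxy)-2-bromophenyl]-1-[(tert-butyldimethylsilyl)oxy]propan-2-ol | CC(C)(C)[Si](C)(C)O[C@H](c1ccc(OCc2ccccc2)c(OCc2ccccc2)c1)[C@@H](Cc1ccc(OCc2ccccc2)c(OCc2ccccc2)c1Br)O
F4 | step 5 | (1R,2R)-2-(benzyloxy)-1-[3,4-bis(benzyloxy)phenyl]-3-[3,4-bis(benzyloxy)-2-bromophenyl]-1-[(tert-butyldimethylsilyl)oxy]propane | CC(C)(C)[Si](C)(C)O[C@H](c1ccc(OCc2ccccc2)c(OCc2ccccc2)c1)[C@@H](Cc1ccc(OCc2ccccc2)c(OCc2ccccc2)c1Br)OCc1ccccc1
F5 | step 5 | (1R,2R)-2-(benzyloxy)-1-[3,4-bis(benzyloxy)phenyl]-3-[3,4-bis(benzyloxy)-2-bromophenyl]propan-1-ol | O[C@H](c1ccc(OCc2ccccc2)c(OCc2ccccc2)c1)[C@@H](Cc1ccc(OCc2ccccc2)c(OCc2ccccc2)c1Br)OCc1ccccc1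
F6 | step 7 | (2R,3S,4S)-3,7,8-tris(benzyloxy)-2-[3,4-bis(benzyloxy)phenyl]-3,4-dihydro-2H-chromen-4-yl acetate | CC(=O)O[C@H]1c2ccc(OCc3ccccc3)c(OCc3ccccc3)c2O[C@H](c2ccc(OCc3ccccc3)c(OCc3ccccc3)c2)[C@@H]1OCc1ccccc1
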